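## Analysis of the target

The target 15 is 6-hydroxy-7-methoxy-3-(3,4,5-trimethoxyphenyl)-4H-chromen-4-one, an isoflavone. A benzo ring A is fused to a 4-pyranone ring C, which carries the aryl ring B on C3 and a hydrogen on C2. There is no stereocentre, so the problem is one of connectivity, oxidation level and regiochemistry. Ring A bears a free hydroxyl at C6 next to a methyl ether at C7; the two must be told apart from the first step, because four aryl methyl ethers have to survive and no late ether cleavage with strong Lewis acids is possible. The pyranone is a vinylogous ester whose C2 is opened by hydroxide or amines, so ring C should be closed late and under acid. Once O1 is free as a phenol, ring A is a para-dihydroxybenzene and oxidises easily, so the open-chain stage must be short. The difficulties are to place ring B on C3 and not on C2, and to bring in C2 as one carbon at the aldehyde oxidation level. The strategy rests on the unit C4–C3–C2: C4 and C2 are both at carbonyl level with ring B on the carbon between them, which is the pattern of C3, C4 and C5 of a 3,4-diarylisoxazole with hydrogen at C5.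

## Retrosynthetic reasoning

**15 to 14.** The O1–C2 bond is cut and the C4 carbonyl is written as its primary enamine. This gives the Z amino enal 14, in which C2 is a formyl group and the future O1 is a free phenol. This bond is chosen because it is the only bond of ring C that forms by simple addition of a phenol to a formyl carbon. Forward, aqueous acid must close the ring, dehydrate, and hydrolyse the nitrogen off C4. Only the ortho hydroxyl can reach C2, so there is no regiochemical choice.

**14 to 13.** The amino and formyl groups of 14 are joined through an N–O bond, and both phenols are capped as benzyl ethers. This gives the isoxazole 13. The isoxazole stores C4 and C2 at the correct oxidation levels in a robust aromatic ring, with ring B fixed between them. One hydrogenation should cleave the N–O bond and both benzyl ethers. Benzyl is chosen for both oxygens so that no separate deprotection step is needed.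

**13 to 11 and 10 (through 12).** The isoxazole is cut at the bond between its C3 and C4 (C4–C3 of the target) and at the bond between its oxygen and C5 (the oxygen on C2 of the target). This gives the ring A nitrile oxide 11 and the ring B enamine 10. It is the convergent cut: it makes the only ring C carbon–carbon bond that is not already in a bought fragment and joins the two aryl halves. The forward cycloaddition passes through the aminoisoxazoline 12, which must lose 9 to become aromatic. Spontaneous loss is not assumed; acid is added in the same flask to drive it. The isoxazole oxygen is only a placeholder that holds C2 at the aldehyde level. The ring oxygen of 15 is the phenolic oxygen already on ring A.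

**11 back to 1.** The nitrile oxide 11 comes from the hydroximoyl chloride 5 by dehydrochlorination in the flask. Compound 5 comes from the oxime 4 by C-chlorination, and 4 from the aldehyde 3. The formyl group of 3 is removed to give the bis(benzyl) ether 2, whose most activated free position is para to the methoxy group and ortho to a benzyloxy group. Compound 2 is the double benzyl ether of the commercial hydroquinone 1. The ring A pattern, with its two different oxygens, is therefore bought and not built.

**10 back to 6.** The enamine 10 is the condensation product of the arylacetaldehyde 8 with 9. Compound 8 is the one-carbon homologue of the commercial aldehyde 6, reached through the enol ether 7. The carbon added here becomes C2 of 15, so C2 arrives at the aldehyde oxidation level together with ring B.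

## Alternatives that were turned down

**Alternative 1: ring A built by a Diels–Alder benzannulation.**
- Disconnection: the C5–C6 and C4a–C8a bonds of ring A.
- Key step: the diene 4-(benzyloxy)-1,3-dimethoxy-1-(trimethylsilyloxy)buta-1,3-diene A1 adds to the terminal ynone 1-(3,4,5-trimethoxyphenyl)but-3-yn-2-one A2. Loss of the methoxy group from the ketal carbon and desilylation aromatise the adduct to the 2-hydroxydeoxybenzoin A3.
- For it: regiochemistry is encoded by the diene, whose nucleophilic terminus meets the β-carbon of the ynone. The ortho hydroxyl and the C6 benzyl ether come out already differentiated. A3 is the classical isoflavone precursor, so the endgame (one-carbon formylation with cyclisation, then debenzylation) is textbook chemistry. On the endgame this alternative is stronger than the chosen route, which must pass through a sensitive amino enal.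
- Against it: the key step is spent on an aromatic ring that can be bought with its oxygens in place. A1 is a tetra-oxygenated, hydrolytically fragile diene needing several steps and a defined geometry at its benzyloxy terminus. A2 has a methylene flanked by an aryl group and an ynone, which is prone to enolisation, silyl transfer and isomerisation to an allenyl ketone. C2 still has to be added afterwards.
- Comparison: the overall step count would not be lower. The chosen strategy buys ring A and makes the C4–C3 bond while joining the two halves, with C2 already attached.

**Alternative 2: aryne annulation with an α-formyl arylacetate.**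
- Disconnection: O1–C8a and C4–C4a.
- Key step: fluoride releases the symmetric aryne from 4,5-bis(benzyloxy)-2-(trimethylsilyl)phenyl triflate A4. The enolate oxygen of methyl 3-oxo-2-(3,4,5-trimethoxyphenyl)propanoate A5 adds to it, and the resulting aryl anion attacks the ester to close ring C as the isoflavone A6.
- For it: on bond economy it is stronger than the chosen route. Two ring bonds form in one step, the product is already at the isoflavone oxidation level, and A5 is one Claisen formylation away from a simple ester.
- Against it: three structural points.
  - The symmetric aryne forces two identical benzyl ethers. After debenzylation to the catechol A7, O7 must be methylated selectively in the presence of O6. The only handle is the somewhat higher acidity of the 7-hydroxyl, which is para to the carbonyl. An unsymmetrical aryne would move the problem into the aryne addition, where remote alkoxy groups give little control.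
  - The enolate of A5 is ambident. Attack through carbon, followed by acyl transfer, is the usual course of β-dicarbonyl enolates with arynes, and the O-arylation needed here competes with it.
  - A4 itself needs a multistep preparation.
- Comparison: the chosen strategy takes two extra unmasking steps but fixes the O6/O7 pattern in the first step. Its regiochemistry rests on the polarisation of an enamine and not on a ratio.

**Alternative 3: carbene insertion into an O-methyl C–H bond.**
- Disconnection: C2–C3, with C2 coming from an ether methyl group.
- Key step: the deoxybenzoin A8 is converted by diazo transfer into the diazo ketone A9. Rh2(OAc)4 (divalent rhodium) turns A9 into an aryl acyl carbenoid at C3, which inserts into a C–H bond of the ortho methoxy group and closes ring C as the racemic isoflavanone A10.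
- For it: no one-carbon reagent is needed because C2 is already in the molecule, the ring A oxygens are differentiated from the start, and no N–O reduction is required. On atom economy and novelty this alternative is stronger.
- Against it: three points.
  - The ether oxygen sits in a 1,5 relation to the carbene carbon. Lone-pair attack gives a five-membered oxonium ylide, and a Stevens-type methyl shift would then contract the ring to a benzofuranone. The wanted insertion needs a six-membered transition state, which is normally slower. Wolff rearrangement and Buchner-type addition to ring B are further outlets.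
  - A10 is at the wrong oxidation level and has a C3 stereocentre that serves no purpose. Dehydrogenation across C2–C3 and debenzylation add two steps.
  - A8 has to be made anyway. Its ortho-hydroxy analogue would give the isoflavone by classical formylation in one step, so the carbene detour costs steps.
- Comparison: the chosen strategy introduces C2 at the aldehyde level from the outset. Its key step belongs to a known reaction class and leaves no stereocentre to erase afterwards.

Key step: step 8

Remark: 7 is formed as an E/Z mixture and 12 as a racemic trans pair (one enantiomer drawn). Neither feature survives into later compounds, so no control is attempted.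

## Route

Step 1
Reactants: 1 2-methoxyhydroquinone (2-methoxybenzene-1,4-diol)
Product: 2 1,4-bis(benzyloxy)-2-methoxybenzene
Conditions: BnBr (2.3 equiv), K2CO3, DMF, argon, rt → 60 °C
Reagents that add atoms: benzyl bromide, BrCc1ccccc1
Why: Double Williamson etherification of both phenoxides with a reactive benzylic bromide; working under argon keeps the electron-rich hydroquinone from oxidising to the quinone before both oxygens are capped.

Step 2
Reactants: 2 1,4-bis(benzyloxy)-2-methoxybenzene
Product: 3 2,5-bis(benzyloxy)-4-methoxybenzaldehyde
Conditions: POCl3, DMF, 0 → 75 °C; then aq NaOAc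
Reagents that add atoms: N,N-dimethylformamide, CN(C)C=O (formyl carbon); water, O (carbonyl oxygen)
Why: Vilsmeier–Haack formylation; the chloroiminium ion should attack the position para to the methoxy group and ortho to one benzyloxy group, the most activated unhindered site, as in the formylation of other 1,2,4-trialkoxybenzenes. The position between the two ethers is shielded, the remaining one is activated by a single ortho oxygen, and benzyl aryl ethers tolerate the conditions.

Step 3
Reactants: 3 2,5-bis(benzyloxy)-4-methoxybenzaldehyde
Product: 4 (E)-2,5-bis(benzyloxy)-4-methoxybenzaldehyde oxime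
Conditions: NH2OH·HCl, NaOAc, EtOH/H2O, rt → 50 °C
Reagents that add atoms: hydroxylamine hydrochloride, Cl.NO
Why: Oxime formation by condensation of an aromatic aldehyde with hydroxylamine under acetate buffering; the E aldoxime is the thermodynamic product.

Step 4
Reactants: 4 (E)-2,5-bis(benzyloxy)-4-methoxybenzaldehyde oxime
Product: 5 (Z)-2,5-bis(benzyloxy)-N-hydroxy-4-methoxybenzenecarboximidoyl chloride
Conditions: NCS (1.05 equiv), DMF, 0 °C → rt; aqueous work-up, used crude
Reagents that add atoms: N-chlorosuccinimide, O=C1CCC(=O)N1Cl
Why: C-chlorination of an aldoxime with NCS in DMF, the standard way to a hydroximoyl chloride as nitrile oxide precursor; one equivalent at low temperature is used to hold back electrophilic chlorination of the alkoxy-rich ring.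

Step 5
Reactants: 6 3,4,5-trimethoxybenzaldehyde
Product: 7 1,2,3-trimethoxy-5-(2-methoxyvinyl)benzene (E/Z mixture)
Conditions: MeOCH2PPh3Cl, KOtBu, THF, 0 °C → rt
Reagents that add atoms: (methoxymethyl)triphenylphosphonium chloride, COC[P+](c1ccccc1)(c1ccccc1)c1ccccc1.[Cl-]
Why: Wittig reaction of a non-enolisable aromatic aldehyde with methoxymethylenetriphenylphosphorane, a one-carbon homologation; the alkene geometry is irrelevant because both isomers hydrolyse to the same aldehyde.

Step 6
Reactants: 7 1,2,3-trimethoxy-5-(2-methoxyvinyl)benzene
Product: 8 2-(3,4,5-trimethoxyphenyl)acetaldehyde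
Conditions: 2 M HCl, THF, 50 °C; used at once
Reagents that add atoms: water, O
Why: Acid-catalysed enol ether hydrolysis through C-protonation, hemiacetal formation and loss of methanol; the arylacetaldehyde is taken on immediately because it self-condenses on standing.

Step 7
Reactants: 8 2-(3,4,5-trimethoxyphenyl)acetaldehyde; 9 pyrrolidine
Product: 10 1-[(E)-2-(3,4,5-trimethoxyphenyl)vinyl]pyrrolidine
Conditions: 9 (1.1 equiv), 4 Å molecular sieves, CH2Cl2, 0 °C → rt; filter, evaporate, high vacuum, used crude
Reagents that add atoms: none
Why: Enamine formation by dehydrating condensation of an enolisable aldehyde with a secondary amine; conjugation with ring B and allylic strain should make the E isomer the only significant one. Excess 9 is pumped off so that no free secondary amine meets the nitrile oxide.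

Step 8
Reactants: 5 (Z)-2,5-bis(benzyloxy)-N-hydroxy-4-methoxybenzenecarboximidoyl chloride; 10 1-[(E)-2-(3,4,5-trimethoxyphenyl)vinyl]pyrrolidine
Product: 13 3-[2,5-bis(benzyloxy)-4-methoxyphenyl]-4-(3,4,5-trimethoxyphenyl)isoxazole, via nitrile oxide 11 (not isolated), via 5-pyrrolidinylisoxazoline 12 (not isolated)
Conditions: 5 added slowly to 10 (1.5 equiv) and Et3N (1.2 equiv), CH2Cl2, 0 °C → rt; then TFA, 40 °C
Reagents that add atoms: none
Why: Et3N removes HCl from 5 by 1,3-elimination and releases nitrile oxide 11 at low stationary concentration in the presence of excess 10. The electron-rich enamine and the electrophilic dipole should combine in a concerted but strongly asynchronous 1,3-dipolar cycloaddition; the closest known reaction type is the nitrile oxide–enamine cycloaddition to 5-amino-2-isoxazolines, followed by amine elimination to 3,4-disubstituted isoxazoles. The five-membered ring is closed intermolecularly in a (3+2) mode, with the C–C bond (C4–C3 of the target) forming ahead of the C–O bond (oxygen on the future C2). Regiochemistry is the selectivity the step needs: the nitrogen lone pair of 10 places the largest HOMO coefficient on the carbon bearing ring B, which bonds to the electrophilic carbon of 11, while the dipole oxygen ends on the aminal carbon; the opposite orientation has no electronic support. The two new stereocentres of 12 are set trans by suprafacial addition to the E alkene, but neither needs control because both are erased in the same flask. TFA protonates the pyrrolidine nitrogen of 12, the ring oxygen assists its departure, and loss of the C4 proton aromatises the ring to 13. Dimerisation of 11 to a furoxan is the competing process and is held back by slow addition, excess 10 and the ortho benzyloxy group next to the dipole; the benzyl and methyl ethers are inert throughout.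

Step 9
Reactants: 13 3-[2,5-bis(benzyloxy)-4-methoxyphenyl]-4-(3,4,5-trimethoxyphenyl)isoxazole
Product: 14 (Z)-3-amino-3-(2,5-dihydroxy-4-methoxyphenyl)-2-(3,4,5-trimethoxyphenyl)prop-2-enal
Conditions: H2 (1 atm), 10% Pd/C, EtOAc/EtOH, rt; filtered under argon, used crude
Reagents that add atoms: none
Why: Catalytic hydrogenolysis should cleave the weak N–O bond of the isoxazole to the Z amino enal, a hydrogen-bonded vinylogous formamide that resists further reduction, and should remove both benzyl ethers in the same operation while leaving the aryl methyl ethers alone. Partial ring closure of 14 at this stage would be harmless because step 10 converges.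

Step 10
Reactants: 14 (Z)-3-amino-3-(2,5-dihydroxy-4-methoxyphenyl)-2-(3,4,5-trimethoxyphenyl)prop-2-enal
Product: 15 6-hydroxy-7-methoxy-3-(3,4,5-trimethoxyphenyl)-4H-chromen-4-one
Conditions: 2 M HCl, MeOH (degassed), 60 °C
Reagents that add atoms: water, O
Why: Acid-promoted cyclodehydration with enaminone hydrolysis, the closing stage of the classical isoflavone synthesis from α-formyl deoxybenzoins: the ortho hydroxyl adds to the formyl carbon C2 in a 6-exo closure, dehydration gives the 4-aminobenzopyrylium ion, and water replaces nitrogen at C4 with loss of ammonium. The second phenol cannot reach an electrophilic carbon and becomes the 6-hydroxyl.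

## Compound list

1 | 2-methoxyhydroquinone (2-methoxybenzene-1,4-diol) | COc1cc(O)ccc1O | starting material
2 | 1,4-bis(benzyloxy)-2-methoxybenzene | COc1cc(OCc2ccccc2)ccc1OCc1ccccc1 | intermediate
3 | 2,5-bis(benzyloxy)-4-methoxybenzaldehyde | O=Cc1cc(OCc2ccccc2)c(OC)cc1OCc1ccccc1 | intermediate
4 | (E)-2,5-bis(benzyloxy)-4-methoxybenzaldehyde oxime | O/N=C/c1cc(OCc2ccccc2)c(OC)cc1OCc1ccccc1 | intermediate
5 | (Z)-2,5-bis(benzyloxy)-N-hydroxy-4-methoxybenzenecarboximidoyl chloride | O/N=C(\Cl)c1cc(OCc2ccccc2)c(OC)cc1OCc1ccccc1 | intermediate
6 | 3,4,5-trimethoxybenzaldehyde | COc1cc(C=O)cc(OC)c1OC | starting material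
7 | 1,2,3-trimethoxy-5-(2-methoxyvinyl)benzene (E/Z mixture) | COC=Cc1cc(OC)c(OC)c(OC)c1 | intermediate
8 | 2-(3,4,5-trimethoxyphenyl)acetaldehyde | COc1cc(CC=O)cc(OC)c1OC | intermediate
9 | pyrrolidine | C1CCNC1 | starting material
10 | 1-[(E)-2-(3,4,5-trimethoxyphenyl)vinyl]pyrrolidine | COc1cc(/C=C/N2CCCC2)cc(OC)c1OC | intermediate
11 | 2,5-bis(benzyloxy)-4-methoxybenzonitrile oxide | [O-][N+]#Cc1cc(OCc2ccccc2)c(OC)cc1OCc1ccccc1 | intermediate (not isolated)
12 | trans-3-[2,5-bis(benzyloxy)-4-methoxyphenyl]-5-(pyrrolidin-1-yl)-4-(3,4,5-trimethoxyphenyl)-4,5-dihydroisoxazole (racemic, one enantiomer drawn) | COc1cc(OCc2ccccc2)c(C2=NO[C@H](N3CCCC3)[C@H]2c2cc(OC)c(OC)c(OC)c2)cc1OCc1ccccc1 | intermediate (not isolated)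
13 | 3-[2,5-bis(benzyloxy)-4-methoxyphenyl]-4-(3,4,5-trimethoxyphenyl)isoxazole | COc1cc(OCc2ccccc2)c(-c2nocc2-c2cc(OC)c(OC)c(OC)c2)cc1OCc1ccccc1 | intermediate
14 | (Z)-3-amino-3-(2,5-dihydroxy-4-methoxyphenyl)-2-(3,4,5-trimethoxyphenyl)prop-2-enal | N/C(=C(\C=O)c1cc(OC)c(OC)c(OC)c1)c1cc(O)c(OC)cc1O | intermediate
15 | 6-hydroxy-7-methoxy-3-(3,4,5-trimethoxyphenyl)-4H-chromen-4-one | COc1cc2occ(-c3cc(OC)c(OC)c(OC)c3)c(=O)c2cc1O | target

## Step count and risk

Total step count: 10. Longest linear sequence: 7 steps (1, 2, 3, 4, 8, 9, 10). The ring B branch (steps 5 to 7) joins at step 8.

**Step 8 (key step).**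
- What may go wrong: dimerisation of the nitrile oxide can outrun the cycloaddition if the enamine has partly hydrolysed. Residual secondary amine can add to the dipole. Elimination of the amine from the cycloadduct may stall.
- Fallback: it sets out from 5 and changes the dipolarophile and the source of regiocontrol. Compound 5 is treated with Et3N in 1,2-dichloroethane at rt in the presence of commercial 5-ethynyl-1,2,3-trimethoxybenzene F1 and catalytic Cp*RuCl(cod), a divalent ruthenium complex. Ruthenium-catalysed cycloaddition of nitrile oxides to terminal alkynes is known to give 3,4-disubstituted isoxazoles, the reverse of the thermal orientation. This should give 13 directly, where the route is rejoined.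

**Step 4.**
- What may go wrong: electrophilic chlorination of the trialkoxy ring can compete with chlorination at the oxime carbon, because ring A is strongly activated.
- Fallback: it sets out from 3 and avoids electrophilic chlorine at the dipole-forming stage. Pinnick oxidation (NaClO2, NaH2PO4, 2-methyl-2-butene) gives 2,5-bis(benzyloxy)-4-methoxybenzoic acid F2. Carbodiimide coupling with O-(tert-butyldiphenylsilyl)hydroxylamine gives 2,5-bis(benzyloxy)-N-[(tert-butyldiphenylsilyl)oxy]-4-methoxybenzamide F3. Dehydration of F3 with Tf2O and Et3N in CH2Cl2 at −40 °C is a known way to generate nitrile oxides. This releases 11 in solution, to which 10 is added, so the route is rejoined at 11 within step 8.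

**Step 9.**
- What may go wrong: the hydrogenation may stall after partial debenzylation through catalyst poisoning by the amine, or go on to saturate the amino enal. The hydroquinone-type ring may oxidise in air during filtration.
- Fallback: it sets out from 13 and separates the two reductions. Mo(CO)6 (zerovalent molybdenum) in MeCN/H2O at reflux cleaves only the N–O bond and gives (Z)-3-amino-3-[2,5-bis(benzyloxy)-4-methoxyphenyl]-2-(3,4,5-trimethoxyphenyl)prop-2-enal F4. BCl3 with pentamethylbenzene in CH2Cl2 at −78 °C then removes both benzyl ethers while sparing the methyl ethers. This gives 14, where the route is rejoined.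

**Step 6.**
- What may go wrong: acid-catalysed aldol self-condensation and air oxidation of the arylacetaldehyde during the hydrolysis, which would erode the material before the enamine is made.
- Fallback: it sets out from 6 and produces the aldehyde by oxidation under non-acidic conditions. Wittig methylenation (Ph3PCH3Br, KOtBu) gives 1,2,3-trimethoxy-5-vinylbenzene F5. Hydroboration with 9-BBN and oxidation with NaOH/H2O2 gives 2-(3,4,5-trimethoxyphenyl)ethanol F6. Dess–Martin periodinane in CH2Cl2 gives 8, where the route is rejoined and 8 is condensed with 9 at once.

## Further compounds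

F1 | step 8 | 5-ethynyl-1,2,3-trimethoxybenzene | C#Cc1cc(OC)c(OC)c(OC)c1
F2 | step 4 | 2,5-bis(benzyloxy)-4-methoxybenzoic acid | OC(=O)c1cc(OCc2ccccc2)c(OC)cc1OCc1ccccc1
F3 | step 4 | 2,5-bis(benzyloxy)-N-[(tert-butyldiphenylsilyl)oxy]-4-methoxybenzamide | CC(C)(C)[Si](ONC(=O)c1cc(OCc2ccccc2)c(OC)cc1OCc1ccccc1)(c1ccccc1)c1ccccc1
F4 | step 9 | (Z)-3-amino-3-[2,5-bis(benzyloxy)-4-methoxyphenyl]-2-(3,4,5-trimethoxyphenyl)prop-2-enal | N/C(=C(\C=O)c1cc(OC)c(OC)c(OC)c1)c1cc(OCc2ccccc2)c(OC)cc1OCc1ccccc1
F5 | step 6 | 1,2,3-trimethoxy-5-vinylbenzene | C=Cc1cc(OC)c(OC)c(OC)c1
F6 | step 6 | 2-(3,4,5-trimethoxyphenyl)ethanol | OCCc1cc(OC)c(OC)c(OC)c1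
A1 | alternative 1 | 4-(benzyloxy)-1,3-dimethoxy-1-(trimethylsilyloxy)buta-1,3-diene | COC(O[Si](C)(C)C)=CC(OC)=COCc1ccccc1
A2 | alternative 1 | 1-(3,4,5-trimethoxyphenyl)but-3-yn-2-one | C#CC(=O)Cc1cc(OC)c(OC)c(OC)c1
A3 | alternative 1 | 1-[5-(benzyloxy)-2-hydroxy-4-methoxyphenyl]-2-(3,4,5-trimethoxyphenyl)ethanone | COc1cc(O)c(cc1OCc1ccccc1)C(=O)Cc1cc(OC)c(OC)c(OC)c1
A4 | alternative 2 | 4,5-bis(benzyloxy)-2-(trimethylsilyl)phenyl trifluoromethanesulfonate | C[Si](C)(C)c1cc(OCc2ccccc2)c(OCc2ccccc2)cc1OS(=O)(=O)C(F)(F)F
A5 | alternative 2 | methyl 3-oxo-2-(3,4,5-trimethoxyphenyl)propanoate | COC(=O)C(C=O)c1cc(OC)c(OC)c(OC)c1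
A6 | alternative 2 | 6,7-bis(benzyloxy)-3-(3,4,5-trimethoxyphenyl)chromen-4-one | O=c1c(-c2cc(OC)c(OC)c(OC)c2)coc2cc(OCc3ccccc3)c(OCc3ccccc3)cc12
A7 | alternative 2 | 6,7-dihydroxy-3-(3,4,5-trimethoxyphenyl)chromen-4-one | O=c1c(-c2cc(OC)c(OC)c(OC)c2)coc2cc(O)c(O)cc12
A8 | alternative 3 | 1-[5-(benzyloxy)-2,4-dimethoxyphenyl]-2-(3,4,5-trimethoxyphenyl)ethanone | COc1cc(OC)c(cc1OCc1ccccc1)C(=O)Cc1cc(OC)c(OC)c(OC)c1
A9 | alternative 3 | 1-[5-(benzyloxy)-2,4-dimethoxyphenyl]-2-diazo-2-(3,4,5-trimethoxyphenyl)ethanone | COc1cc(OC)c(cc1OCc1ccccc1)C(=O)C(=[N+]=[N-])c1cc(OC)c(OC)c(OC)c1
A10 | alternative 3 | 6-(benzyloxy)-7-methoxy-3-(3,4,5-trimethoxyphenyl)chroman-4-one (racemic) | COc1cc2OCC(c3cc(OC)c(OC)c(OC)c3)C(=O)c2cc1OCc1ccccc1
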